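Both prenyl carbons of the target sit ortho to a phenolic oxygen: C6 of ring A beside O5, and C3′ of ring B beside O4′. The route therefore hangs both five-carbon units on these oxygens as 1,1-dimethylallyl ethers of 7-O-TIPS-genistein and lets two aromatic Claisen shifts carry them to carbon in one heating; because C4a is substituted, O5 can deliver only to C6, not to C8. The precursor is the flat 5,4′-bis(tert-allyl) ether of the isoflavone. The single stereocentre, C3 of the pyranone ring, is set afterwards by ruthenium transfer hydrogenation with dynamic kinetic resolution, followed by reoxidation at C4.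

Key step: step 4

Remark: isoflavone numbering is used throughout (O1, C2, C3, C4=O, C4a, C5–C8, C8a; primed positions on the 3-aryl ring). The target is the 3R isoflavanone, and 3-chloro-3-methylbut-1-yne is taken as the commercial source of the tertiary five-carbon unit.

Step 1
Reactants: 1 genistein (5,7,4′-trihydroxyisoflavone); 2 triisopropylsilyl chloride
Product: 3 5,4′-dihydroxy-7-(triisopropylsilyloxy)isoflavone
Conditions: t-BuOK (1.0 equiv), DMF, 0 °C; then TIPSCl (1.0 equiv), 0 °C
Reagents that add atoms: triisopropylsilyl chloride (2), CC(C)[Si](Cl)(C(C)C)C(C)C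
Why: Phenoxide O-silylation: one equivalent of base should form only the anion of the most acidic hydroxyl (7-OH, para to the C4 carbonyl), which is silylated on oxygen while 4′-OH and the hydrogen-bonded 5-OH stay protonated; TIPS is chosen as the most base-tolerant common silyl group.

Step 2
Reactants: 3 5,4′-dihydroxy-7-(triisopropylsilyloxy)isoflavone; 4 3-chloro-3-methylbut-1-yne
Product: 6 5,4′-bis(2-methylbut-3-yn-2-yloxy)-7-(triisopropylsilyloxy)isoflavone, via 4′-mono(2-methylbut-3-yn-2-yl) ether 5 (not isolated)
Conditions: 4 (5 equiv), DBU (5 equiv), CuCl2 (anhydrous, 2 mol %), dry MeCN, 0 °C → rt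
Reagents that add atoms: 3-chloro-3-methylbut-1-yne (4), CC(C)(Cl)C#C
Why: Copper-catalysed propargylic etherification of phenols: a copper acetylide loses chloride to a copper allenylidene that the phenoxides capture at the tertiary carbon, first at O4′ and then, with excess reagent, at the hydrogen-bonded O5, and the dry, alcohol-free medium should leave the aryl silyl ether intact.

Step 3
Reactants: 6 5,4′-bis(2-methylbut-3-yn-2-yloxy)-7-(triisopropylsilyloxy)isoflavone
Product: 8 5,4′-bis(2-methylbut-3-en-2-yloxy)-7-(triisopropylsilyloxy)isoflavone, via 4′-allyl 5-propargyl diether 7 (not isolated)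
Conditions: H2 (1 atm), Lindlar catalyst (Pd/CaCO3, Pb-poisoned), quinoline, EtOAc, rt, stopped after 2 equiv H2
Reagents that add atoms: none
Why: Lindlar semihydrogenation should stop each terminal alkyne at the alkene (the less hindered 4′-alkyne first), and the poisoned catalyst should not touch the pyranone C2=C3 bond, the aryl ethers or the silyl ether.

Step 4
Reactants: 8 5,4′-bis(2-methylbut-3-en-2-yloxy)-7-(triisopropylsilyloxy)isoflavone
Product: 12 5,4′-dihydroxy-6,3′-bis(3-methylbut-2-enyl)-7-(triisopropylsilyloxy)isoflavone, via C6 dienone 9 (not isolated), via 6-prenyl 4′-ether 10 (not isolated), via C3′ dienone 11 (not isolated)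
Conditions: PhNEt2 (degassed), 125 °C, Ar
Reagents that add atoms: none
Why: Each aryl 1,1-dimethylallyl ether should undergo a concerted, chair-like [3,3]-sigmatropic shift in which the O–C(tertiary) bond breaks while the terminal CH2 of the vinyl group bonds to the ortho ring carbon, giving a cyclohexa-2,4-dienone (9 from the O5 ether, 11 from the O4′ ether) that carries a linear 3-methylbut-2-enyl group because the allyl unit is transposed; loss of the ring proton then restores the phenol. This is the aromatic (ortho) Claisen rearrangement of tertiary allyl aryl ethers, which runs well below the temperature needed for primary allyl ethers and is established for ethers of ortho-acyl phenols. No ring is closed and no stereocentre remains, since the sp3 centres at C6 and C3′ exist only in the dienones. The step needs C6 over C8 and single migration on ring B: O5 has only one unsubstituted ortho carbon (C6, because C4a belongs to the pyranone), and O4′ has two identical ortho carbons but only one allyl group. The C6 dienone should enolise to the chelated 5-hydroxyl faster than it can undergo a second [3,3] (Cope) shift to C8, which would also have to build a quaternary reverse-prenyl centre. The non-polar, weakly basic amine solvent disfavours ionisation of the tertiary ethers and acid-type closure of the new ortho-prenylphenols to chromans.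

Step 5
Reactants: 12 5,4′-dihydroxy-6,3′-bis(3-methylbut-2-enyl)-7-(triisopropylsilyloxy)isoflavone; 13 tert-butyldimethylsilyl trifluoromethanesulfonate
Product: 15 5,4′-bis(tert-butyldimethylsilyloxy)-6,3′-bis(3-methylbut-2-enyl)-7-(triisopropylsilyloxy)isoflavone, via 4′-mono-TBS ether 14 (not isolated)
Conditions: TBSOTf (3 equiv), 2,6-lutidine (4 equiv), CH2Cl2, 0 °C → rt; aq. NaHCO3 work-up
Reagents that add atoms: tert-butyldimethylsilyl trifluoromethanesulfonate (13), CC(C)(C)[Si](C)(C)OS(=O)(=O)C(F)(F)F
Why: Phenol silylation with a silyl triflate and a hindered pyridine base: the triflate is reactive enough for the hydrogen-bonded, doubly flanked 5-OH after 4′-OH has reacted, and capping every phenol as a silyl ether prepares a single fluoride deprotection at the end.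

Step 6
Reactants: 15 5,4′-bis(tert-butyldimethylsilyloxy)-6,3′-bis(3-methylbut-2-enyl)-7-(triisopropylsilyloxy)isoflavone
Product: 17 (3R,4R)-cis-5,4′-bis(tert-butyldimethylsilyloxy)-6,3′-bis(3-methylbut-2-enyl)-7-(triisopropylsilyloxy)isoflavan-4-ol, via racemic isoflavanone 16 (not isolated)
Conditions: RuCl[(R,R)-TsDPEN](p-cymene) (5 mol %), HCO2H/Et3N (5:2), EtOAc, 40 °C
Reagents that add atoms: none
Why: Noyori-type asymmetric transfer hydrogenation with dynamic kinetic resolution: Ru–H should first reduce C2=C3 in the conjugate sense to isoflavanone 16, whose C3 epimerises through the enol faster than the ketone is reduced, and the (R,R)-catalyst should deliver hydride to the C4 face that gives the 4R benzylic carbinol (the usual sense for aryl ketones with this ligand) and anti to the 3-aryl group, so that C3 (R) and C4 (R) are set together as the cis pair while the isolated prenyl alkenes stay inert.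

Step 7
Reactants: 17 (3R,4R)-cis-5,4′-bis(tert-butyldimethylsilyloxy)-6,3′-bis(3-methylbut-2-enyl)-7-(triisopropylsilyloxy)isoflavan-4-ol
Product: 18 (3R)-5,4′-bis(tert-butyldimethylsilyloxy)-6,3′-bis(3-methylbut-2-enyl)-7-(triisopropylsilyloxy)isoflavanone
Conditions: Dess–Martin periodinane (1.3 equiv), NaHCO3, CH2Cl2, 0 °C → rt
Reagents that add atoms: none
Why: Dess–Martin oxidation of the benzylic secondary alcohol under buffered, non-enolising conditions should return the C4 ketone without touching C3, so the 3R configuration from step 6 is carried over, and the fully silylated phenols are shielded from the oxidant.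

Step 8
Reactants: 18 (3R)-5,4′-bis(tert-butyldimethylsilyloxy)-6,3′-bis(3-methylbut-2-enyl)-7-(triisopropylsilyloxy)isoflavanone
Product: 21 (3R)-5,7,4′-trihydroxy-6,3′-bis(3-methylbut-2-enyl)isoflavanone, via 5-hydroxy disilyl ether 19 (not isolated), via 4′-TBS ether 20 (not isolated)
Conditions: TBAF (3.5 equiv)/AcOH (4 equiv), THF, 0 °C; pH 6 phosphate work-up
Reagents that add atoms: none
Why: Fluoride-mediated cleavage of aryl silyl ethers (expected order: O5 next to the carbonyl, then the activated O7, then O4′), buffered with acetic acid so that the medium never turns basic and the α-aryl ketone centre C3 is not enolised, while the absence of strong acid keeps the prenyl groups from closing onto the neighbouring phenols.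

Compound list
1 | genistein (5,7,4′-trihydroxyisoflavone) | O=c1c(-c2ccc(O)cc2)coc2cc(O)cc(O)c12 | starting material
2 | triisopropylsilyl chloride | CC(C)[Si](Cl)(C(C)C)C(C)C | starting material
3 | 5,4′-dihydroxy-7-(triisopropylsilyloxy)isoflavone | O=c1c(-c2ccc(O)cc2)coc2cc(O[Si](C(C)C)(C(C)C)C(C)C)cc(O)c12 | intermediate
4 | 3-chloro-3-methylbut-1-yne | CC(C)(Cl)C#C | starting material
5 | 5-hydroxy-4′-(2-methylbut-3-yn-2-yloxy)-7-(triisopropylsilyloxy)isoflavone | C#CC(C)(C)Oc1ccc(-c2coc3cc(O[Si](C(C)C)(C(C)C)C(C)C)cc(O)c3c2=O)cc1 | intermediate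
6 | 5,4′-bis(2-methylbut-3-yn-2-yloxy)-7-(triisopropylsilyloxy)isoflavone | C#CC(C)(C)Oc1ccc(-c2coc3cc(O[Si](C(C)C)(C(C)C)C(C)C)cc(OC(C)(C)C#C)c3c2=O)cc1 | intermediate
7 | 4′-(2-methylbut-3-en-2-yloxy)-5-(2-methylbut-3-yn-2-yloxy)-7-(triisopropylsilyloxy)isoflavone | C=CC(C)(C)Oc1ccc(-c2coc3cc(O[Si](C(C)C)(C(C)C)C(C)C)cc(OC(C)(C)C#C)c3c2=O)cc1 | intermediate
8 | 5,4′-bis(2-methylbut-3-en-2-yloxy)-7-(triisopropylsilyloxy)isoflavone | C=CC(C)(C)Oc1ccc(-c2coc3cc(O[Si](C(C)C)(C(C)C)C(C)C)cc(OC(C)(C)C=C)c3c2=O)cc1 | intermediate
9 | 3-[4-(2-methylbut-3-en-2-yloxy)phenyl]-6-(3-methylbut-2-enyl)-7-(triisopropylsilyloxy)-6H-chromene-4,5-dione (ring-A dienone; C6 transient and racemic) | C=CC(C)(C)Oc1ccc(cc1)C1=COC2=C(C1=O)C(=O)C(CC=C(C)C)C(O[Si](C(C)C)(C(C)C)C(C)C)=C2 | intermediate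
10 | 5-hydroxy-6-(3-methylbut-2-enyl)-4′-(2-methylbut-3-en-2-yloxy)-7-(triisopropylsilyloxy)isoflavone | C=CC(C)(C)Oc1ccc(-c2coc3cc(O[Si](C(C)C)(C(C)C)C(C)C)c(CC=C(C)C)c(O)c3c2=O)cc1 | intermediate
11 | 5-hydroxy-6-(3-methylbut-2-enyl)-3-[3-(3-methylbut-2-enyl)-4-oxocyclohexa-1,5-dien-1-yl]-7-(triisopropylsilyloxy)chromen-4-one (ring-B dienone; C3′ transient and racemic) | CC(C)=CCC1C=C(C=CC1=O)c1coc2cc(O[Si](C(C)C)(C(C)C)C(C)C)c(CC=C(C)C)c(O)c2c1=O | intermediate
12 | 5,4′-dihydroxy-6,3′-bis(3-methylbut-2-enyl)-7-(triisopropylsilyloxy)isoflavone | CC(C)=CCc1cc(-c2coc3cc(O[Si](C(C)C)(C(C)C)C(C)C)c(CC=C(C)C)c(O)c3c2=O)ccc1O | intermediate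
13 | tert-butyldimethylsilyl trifluoromethanesulfonate | CC(C)(C)[Si](C)(C)OS(=O)(=O)C(F)(F)F | starting material
14 | 4′-(tert-butyldimethylsilyloxy)-5-hydroxy-6,3′-bis(3-methylbut-2-enyl)-7-(triisopropylsilyloxy)isoflavone | CC(C)=CCc1cc(-c2coc3cc(O[Si](C(C)C)(C(C)C)C(C)C)c(CC=C(C)C)c(O)c3c2=O)ccc1O[Si](C)(C)C(C)(C)C | intermediate
15 | 5,4′-bis(tert-butyldimethylsilyloxy)-6,3′-bis(3-methylbut-2-enyl)-7-(triisopropylsilyloxy)isoflavone | CC(C)=CCc1cc(-c2coc3cc(O[Si](C(C)C)(C(C)C)C(C)C)c(CC=C(C)C)c(O[Si](C)(C)C(C)(C)C)c3c2=O)ccc1O[Si](C)(C)C(C)(C)C | intermediate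
16 | racemic 5,4′-bis(tert-butyldimethylsilyloxy)-6,3′-bis(3-methylbut-2-enyl)-7-(triisopropylsilyloxy)isoflavanone (C3 epimerising) | CC(C)=CCc1cc(C2COc3cc(O[Si](C(C)C)(C(C)C)C(C)C)c(CC=C(C)C)c(O[Si](C)(C)C(C)(C)C)c3C2=O)ccc1O[Si](C)(C)C(C)(C)C | intermediate
17 | (3R,4R)-cis-5,4′-bis(tert-butyldimethylsilyloxy)-6,3′-bis(3-methylbut-2-enyl)-7-(triisopropylsilyloxy)isoflavan-4-ol | CC(C)=CCc1cc([C@@H]2COc3cc(O[Si](C(C)C)(C(C)C)C(C)C)c(CC=C(C)C)c(O[Si](C)(C)C(C)(C)C)c3[C@@H]2O)ccc1O[Si](C)(C)C(C)(C)C | intermediate
18 | (3R)-5,4′-bis(tert-butyldimethylsilyloxy)-6,3′-bis(3-methylbut-2-enyl)-7-(triisopropylsilyloxy)isoflavanone | CC(C)=CCc1cc([C@@H]2COc3cc(O[Si](C(C)C)(C(C)C)C(C)C)c(CC=C(C)C)c(O[Si](C)(C)C(C)(C)C)c3C2=O)ccc1O[Si](C)(C)C(C)(C)C | intermediate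
19 | (3R)-4′-(tert-butyldimethylsilyloxy)-5-hydroxy-6,3′-bis(3-methylbut-2-enyl)-7-(triisopropylsilyloxy)isoflavanone | CC(C)=CCc1cc([C@@H]2COc3cc(O[Si](C(C)C)(C(C)C)C(C)C)c(CC=C(C)C)c(O)c3C2=O)ccc1O[Si](C)(C)C(C)(C)C | intermediate
20 | (3R)-4′-(tert-butyldimethylsilyloxy)-5,7-dihydroxy-6,3′-bis(3-methylbut-2-enyl)isoflavanone | CC(C)=CCc1cc([C@@H]2COc3cc(O)c(CC=C(C)C)c(O)c3C2=O)ccc1O[Si](C)(C)C(C)(C)C | intermediate
21 | (3R)-5,7,4′-trihydroxy-6,3′-bis(3-methylbut-2-enyl)isoflavanone (CNP0206440.1) | CC(C)=CCc1cc([C@@H]2COc3cc(O)c(CC=C(C)C)c(O)c3C2=O)ccc1O | target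

Total step count: 8. Longest linear sequence: 8 steps (1 → 21).

Steps most likely to fail

Step 4 (key step). The freed ortho-prenylphenols accumulate in the hot mixture, where they may close onto their own alkenes or allow the allyl group to travel on, and the strained tertiary O5 ether may ionise instead of rearranging. The fallback sets out from 8 and comes back at 12. The rearrangement would be run as a rearrangement–silylation cascade: 8 is heated in N,N-diethylaniline containing N,O-bis(trimethylsilyl)acetamide, so that each phenol is O-silylated as soon as its dienone enolises. This should give 5,4′-bis(trimethylsilyloxy)-6,3′-bis(3-methylbut-2-enyl)-7-(triisopropylsilyloxy)isoflavone F1, which has no free phenol left to react further. Brief methanolysis of the two labile trimethylsilyl ethers (MeOH, cat. citric acid, 0 °C) should then return 12 with the TIPS ether intact.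

Step 2. Etherification of the hydrogen-bonded 5-hydroxyl may stay incomplete, and the long exposure to amidine base that O5 needs may cause loss or transfer of the 7-silyl group. The fallback sets out from 3 and comes back at 8, bypassing 6 and step 3. It is a Tsuji–Trost O-tert-prenylation: tert-butyl 2-methylbut-3-en-2-yl carbonate F2 (from 2-methylbut-3-en-2-ol, n-BuLi and Boc2O in THF) is treated with Pd(PPh3)4 (cat.) and 3 in THF at 0 °C. The tert-butoxide released on decarboxylation deprotonates the phenols, and each phenoxide should attack the more substituted end of the π-(1,1-dimethylallyl)palladium complex. This installs both 1,1-dimethylallyl ethers directly, with no added base and no alkyne stage.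

Step 6. The three events of the cascade may fail to mesh: conjugate hydride transfer to the electron-rich 5,7-dioxygenated pyranone may be slow, or ketone reduction may outrun C3 epimerisation and erode the cis and enantiomeric purity. The fallback sets out from 15 and comes back at 17. The two reductions are separated: L-Selectride (THF, −78 °C, then NH4Cl) adds hydride to C2 of 15 and the enolate is protonated, so that racemic isoflavanone 16 is isolated. Compound 16 is then submitted on its own to the Ru/(R,R)-TsDPEN transfer hydrogenation, where the base content can be raised independently until epimerisation is faster than reduction. This fallback makes no compound outside the compound list (F0).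

Further compounds
F1 | step 4 | 5,4′-bis(trimethylsilyloxy)-6,3′-bis(3-methylbut-2-enyl)-7-(triisopropylsilyloxy)isoflavone | CC(C)=CCc1cc(-c2coc3cc(O[Si](C(C)C)(C(C)C)C(C)C)c(CC=C(C)C)c(O[Si](C)(C)C)c3c2=O)ccc1O[Si](C)(C)C
F2 | step 2 | tert-butyl 2-methylbut-3-en-2-yl carbonate | C=CC(C)(C)OC(=O)OC(C)(C)C
F0 | step 6 | none | none
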